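A litre per mole per minute cancels when one second-order constant is divided by another, and that bare ratio guides my next run. I must decide when to stop these two flasks.

| flask | substrate | partner A | partner B | time |
|---|---|---|---|---|
| gamma | 0.024 M | 1.50 equiv | 4.00 equiv | 1.5 h |
| eta | 0.024 M | 1.50 equiv | 4.00 equiv | 2.0 h |

    partner B + partner A → second intermediate (k1 = 3.00 L mol⁻¹ min⁻¹)
    substrate + partner B → open intermediate (k2 = 1.23 L mol⁻¹ min⁻¹)
    open intermediate + second intermediate → target (k3 = 270 L mol⁻¹ min⁻¹)
    partner B + target → over-reaction product (k4 = 0.982 L mol⁻¹ min⁻¹)

* which of the two there is more of at the end, gamma (target / over-reaction product)
* which of the two there is more of at the end, eta (target / over-reaction product)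
* target at the end, in percent of the substrate charged, gamma
* target at the end, in percent of the substrate charged, eta

Partner B attacks both substrate and target, as two substrates compete for one enzyme. Both rates carry partner B, so their quotient loses it, and time too. I call the quotient κ, the selectivity factor, 0.798: the constant for partner B on target over the constant for partner B on substrate.

I assume that open intermediate becomes target as it forms, since 270 L mol⁻¹ min⁻¹ stands far above 1.23 L mol⁻¹ min⁻¹. At the start of eta, partner B goes 3.7 times as fast to second intermediate as to open intermediate, so a partner for capture builds early.

Let a be the fraction of substrate left and y the fraction present as target. Then dy/da equals κy/a minus one, which integrates to y = (a^κ − a)/(1 − κ). Target peaks where y = a/κ, at a = 32.7% and y = 41.0%.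

To place time on this curve, I need partner B. Of the 4.00 equiv charged, 1.50 equiv goes to partner A, one equivalent to substrate, and up to one more to over-reaction. Midway, about one equivalent stands free, which is my rough mean. The substrate's time constant is then 33.9 min, and the peak comes at 0.631 h, earlier than the 1.5 h of gamma.

My reckoning leaves a = 7.02% in gamma, hence target 24.7%. In eta it leaves a = 2.89%, hence target 15.0%. Over-reaction product leads in both, with 68.3% in gamma. So I would cut both runs short.

The forecast also names over-reaction product for gamma and over-reaction product for eta, but its target is lower than mine: 17% (14% to 20%) for gamma and 11.5% (9% to 14%) for eta. Its words are “most of the target has over-reacted by 1.5 h”.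

The simulation gives target 16.9% and over-reaction product 79.6% in gamma, and target 11.6% and over-reaction product 86.5% in eta. The forecast stands, and my mean of partner B was too low.

The main reason for the loss is the path from partner B and target to over-reaction product: gamma ends with 16.9% target with that path and 99.0% with it struck out. Gamma's simulated substrate, 3.48%, put into the rule gives 16.7%, and gamma already held 41.3% target at 0.300 h, so I stop there. In the neighbour of eta with 3.80 equiv of partner A, 44.3% substrate remains, so the rule gives 39.2%, and that flask holds 39.4% target.

(The constants used here are invented; the rest is arithmetic.)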